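Early on, the amber flask outruns the red one: at 8.00 h it holds 45.6% target, more than red's 14.5%. Then amber stalls. At 50.0 h it still has 29.4% substrate, while red, on the same charges, is down to 9.1% at 96.0 h. Amber, the hotter run, goes faster and stalls earlier. That reads as loss of catalyst (catalyst deactivation), though a ceiling that falls with heat gives the same picture.

| setting | amber | red | flask |
|---|---|---|---|
| substrate | 0.10 M | 0.10 M | 0.10 M |
| free enzyme | 10 µM | 10 µM | 10 µM |
| temperature | 37 °C | 22 °C | 37 °C |
| remark | the very flask that is asked about, followed so far | run made earlier |  |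
| time |  |  | 2.5 d |

| run | time / h | target / % | substrate / % |
|---|---|---|---|
| amber | 4.00 | 28.2 | 70.0 |
| amber | 8.00 | 45.6 | 52.9 |
| amber | 15.0 | 62.8 | 37.8 |
| amber | 25.0 | 67.5 | 31.6 |
| amber | 50.0 | 69.1 | 29.4 |
| red | 8.00 | 14.5 | 85.2 |
| red | 15.0 | 26.2 | 74.2 |
| red | 30.0 | 49.2 | 50.2 |
| red | 48.0 | 69.3 | 30.3 |
| red | 96.0 | 90.9 | 9.1 |

(scatter of a reading: 0.5 percentage points)

- target, in percent of the substrate first charged, at 2.5 d
- what to do for the largest gain in target; "none" if nothing gains more than 2 percentage points (Friday's / Tuesday's / Sunday's / Monday's / none)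
- target present, with what was taken out counted in, in percent of the substrate first charged, after Friday's
- target present, with what was taken out counted in, in percent of the substrate first charged, after Sunday's

- Friday's: at 2.5 d add free enzyme, 100% of the amount charged, then wait 20 h
- Tuesday's: change nothing and wait 20 h more
- Sunday's: at 2.5 d take out 90% of the target then present, then wait 20 h
- Monday's: at 2.5 d raise the temperature by 10 K, then wait 20 h

- target taken out counts as made
- additions bring no volume worth counting

Here is my own reckoning, one setting at a time.

Time: amber's target rose 4.7 percentage points from 15.0 h to 25.0 h, then 1.6 points over the longer stretch to 50.0 h. So you can put the target at 2.5 d a little above 69.1%, and waiting should stay under the 2 points margin.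

Temperature: red got further at the lower setting, 90.9% against amber's 69.1%, though over a longer run, so expect nothing from 10 K more.

Target: taking out 90% lifts any ceiling, but if the catalyst is lost that gains little, so expect the count to stay put.

Enzyme: assume each charge of free enzyme multiplies c(substrate) by the same factor before it stops. Then the natural log of c(substrate) at the start over c(substrate) at the stall is the charge capacity 1.22. On that assumption, I expect a second charge on amber to leave 8.68% substrate, so about 91.3% target. A ceiling lowers that estimate.

The forecast says 69.8% now (69% to 70.8%) and picks Friday's. It puts Friday's at 91% (84% to 95%) and Sunday's at 70% (69% to 74%). Its ground is “The likelier explanation is enzyme death”.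

The flask gives 70.0% at 2.5 d, and Friday's is best. Friday's changes the target by 11 points, to 81.0%. Tuesday's changes it by −0.13 points, Sunday's by 0.018 points, to 70.0%, and Monday's by −0.71 points.

    substrate + free enzyme ⇌ complex (K = 70.0 L mol⁻¹, k = 5100 L mol⁻¹ min⁻¹, Ea = 51.0 kJ mol⁻¹, ΔH = −31.0 kJ mol⁻¹)
    free enzyme → spent catalyst (k = 0.00590 min⁻¹, Ea = 100 kJ mol⁻¹)
    complex ⇌ free enzyme + target (K = 0.0740 M, k = 17.0 min⁻¹, Ea = 82.0 kJ mol⁻¹, ΔH = −33.0 kJ mol⁻¹)
    free enzyme → unfolded enzyme (k = 3.80 × 10⁻⁴ min⁻¹, Ea = 202 kJ mol⁻¹)
    target → over-reaction product (k = 1.80 × 10⁻⁶ min⁻¹, Ea = 128 kJ mol⁻¹)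
    (constants at 37 °C)

Friday's narrowed the gap to full target by a log of 0.457, less than the capacity of 1.22. The flask has back steps, and their constants at 37 °C put the ceiling at 83.8% target, above Friday's 81.0%. For a neighbour flask charged with 4.0 × 10⁻⁶ M free enzyme, the capacity gives 61.3% substrate, and at 2.5 d that flask holds 56.7%. In the asked flask, free enzyme has a half-life of 2.0 h by the turning into spent catalyst alone, shorter than 30 h by the turning into unfolded enzyme alone. At 2.5 d the catalyst stands at 93.9% spent catalyst and 6.05% unfolded enzyme.

The data are simulated on assumed constants; scatter was added.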